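**Retrosynthetic overview**

1. The epoxide comes last: Shi epoxidation (C3–O/C4–O) of the macrocyclic (3E,6Z)-triene lactone, whose 6Z-alkene comes from Lindlar reduction of a 14-membered enyne.
2. The 14-membered ring is closed at C5–C6 by intramolecular copper-acetylide allylation of an acyclic α-methylene-γ-butyrolactone that carries a terminal alkyne and an allylic chloride.
3. The lactone ring and C13, C14, C1 come from the key C13–O bond formation: proline-catalysed α-aminoxylation of the east aldehyde, followed in the same flask by chelation-controlled indium Barbier addition of the west 2-(bromomethyl)dienoate and lactonisation.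
4. The east aldehyde comes from (S)-citronellal (C12 from the chiral pool); C8–O is set by Sharpless epoxidation and hydride opening, and the alkyne by Ohira–Bestmann homologation.
5. The west bromide comes from prenyl chloride, methyl propiolate and formaldehyde. Ring order: γ-lactone, then 14-membered carbocycle, then epoxide.

Assumption: the target is taken as drawn, i.e. (1S,3R,4R,6Z,8S,12S,13R,14R)-3,4-epoxy-8,13-dihydroxycembra-6,15(17)-dien-16,14-olide; cembrane numbering (C1–C20) is used for locants in the macrocycles and in the explanations.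

**Route**

Step 1
Reactants: 1 (S)-citronellal
Product: 2 (6S)-8,8-dimethoxy-2,6-dimethyloct-2-ene
Conditions: HC(OMe)3, PPTS (cat.), MeOH, 25 °C
Reagents that add atoms: trimethyl orthoformate, COC(OC)OC
Why: Acid-catalysed acetalisation masks the aldehyde for the hydride and base steps that follow and leaves the chiral-pool C12 stereocentre untouched.

Step 2
Reactants: 2 (6S)-8,8-dimethoxy-2,6-dimethyloct-2-ene
Product: 3 (2E,6S)-8,8-dimethoxy-2,6-dimethyloct-2-en-1-ol
Conditions: SeO2 (0.3 equiv), t-BuOOH (anhydrous, in decane), CH2Cl2, 25 °C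
Reagents that add atoms: tert-butyl hydroperoxide, CC(C)(C)OO; selenium dioxide, O=[Se]=O
Why: SeO2-catalysed allylic (Riley) oxidation (ene reaction, then [2,3]-sigmatropic shift) attacks the (E)-methyl of the isopropylidene group and gives the (E)-allylic alcohol.

Step 3
Reactants: 3 (2E,6S)-8,8-dimethoxy-2,6-dimethyloct-2-en-1-ol
Product: 4 [(2R,3R)-3-[(3S)-5,5-dimethoxy-3-methylpentyl]-2-methyloxiran-2-yl]methanol
Conditions: Ti(OiPr)4 (10 mol%), D-(−)-diethyl tartrate (12 mol%), t-BuOOH, 4 Å MS, CH2Cl2, −20 °C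
Reagents that add atoms: tert-butyl hydroperoxide, CC(C)(C)OO
Why: Sharpless asymmetric epoxidation forms the C8–O bond under reagent control; the D-(−)-tartrate catalyst gives the (2R,3R)-epoxy alcohol, which fixes the future C8 configuration.

Step 4
Reactants: 4 [(2R,3R)-3-[(3S)-5,5-dimethoxy-3-methylpentyl]-2-methyloxiran-2-yl]methanol
Product: 5 (2S,6S)-8,8-dimethoxy-2,6-dimethyloctane-1,2-diol
Conditions: LiAlH4, THF, 0 → 25 °C
Reagents that add atoms: none
Why: Hydride opens the trisubstituted 2,3-epoxy alcohol by SN2 attack at the less substituted carbon, so the tertiary C–O bond keeps its configuration (the descriptor becomes S only through a change in CIP ranking).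

Step 5
Reactants: 5 (2S,6S)-8,8-dimethoxy-2,6-dimethyloctane-1,2-diol
Product: 7 (3S,7S)-9,9-dimethoxy-3,7-dimethylnon-1-yn-3-ol, via hydroxy aldehyde 6 (not isolated)
Conditions: IBX, DMSO, 25 °C; crude aldehyde, then dimethyl (1-diazo-2-oxopropyl)phosphonate, K2CO3, MeOH, 0 → 25 °C
Reagents that add atoms: dimethyl (1-diazo-2-oxopropyl)phosphonate, CC(=O)C(=[N+]=[N-])P(=O)(OC)OC
Why: IBX oxidises the primary hydroxyl of the 1,2-diol without glycol cleavage, and the non-epimerisable α-hydroxy aldehyde is homologated at once to the terminal alkyne by the Ohira–Bestmann (Seyferth–Gilbert) reaction.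

Step 6
Reactants: 7 (3S,7S)-9,9-dimethoxy-3,7-dimethylnon-1-yn-3-ol
Product: 8 (3S,7S)-7-hydroxy-3,7-dimethylnon-8-ynal
Conditions: AcOH–THF–H2O (3:1:1), 40 °C
Reagents that add atoms: water, O
Why: Mild acid hydrolysis of the dimethyl acetal frees the aldehyde; the tertiary propargylic alcohol and the β-stereocentre are stable under these conditions.

Step 7
Reactants: 9 prenyl chloride (1-chloro-3-methylbut-2-ene)
Product: 10 (2E)-4-chloro-2-methylbut-2-en-1-ol
Conditions: SeO2 (0.3 equiv), t-BuOOH, CH2Cl2, 25 °C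
Reagents that add atoms: tert-butyl hydroperoxide, CC(C)(C)OO; selenium dioxide, O=[Se]=O
Why: The same (E)-selective SeO2 allylic oxidation of a gem-dimethyl alkene sets the (E)-geometry of the future C3=C4 bond and differentiates the two ends of the C5 unit.

Step 8
Reactants: 10 (2E)-4-chloro-2-methylbut-2-en-1-ol; 11 methyl propiolate
Product: 12 methyl (5E)-7-hydroxy-6-methylhept-5-en-2-ynoate
Conditions: CuI (20 mol%), NaI, K2CO3, DMF, 25 °C
Reagents that add atoms: none
Why: Copper-catalysed alkyne–allyl halide coupling: the copper acetylide of the propiolate displaces the primary allylic halide (via the iodide) by SN2 and gives the skipped enyne; the free alcohol does not interfere.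

Step 9
Reactants: 12 methyl (5E)-7-hydroxy-6-methylhept-5-en-2-ynoate
Product: 13 methyl (5E)-7-chloro-6-methylhept-5-en-2-ynoate
Conditions: NCS, Me2S, CH2Cl2, −20 → 0 °C
Reagents that add atoms: N-chlorosuccinimide, O=C1CCC(=O)N1Cl
Why: Corey–Kim chlorination turns the primary allylic alcohol into the chloride without allylic transposition and without added nucleophiles that could attack the ynoate.

Step 10
Reactants: 13 methyl (5E)-7-chloro-6-methylhept-5-en-2-ynoate
Product: 14 methyl (2Z,5E)-7-chloro-2-(hydroxymethyl)-6-methylhepta-2,5-dienoate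
Conditions: i-Bu2AlH, HMPA, THF, 0 °C; then (CH2O)n, 0 → 25 °C
Reagents that add atoms: formaldehyde (as paraformaldehyde), C=O
Why: Conjugate hydroalumination of the ynoate by the i-Bu2AlH–HMPA complex gives an α-aluminated enoate that formaldehyde traps at the α-carbon (reductive aldol, Baylis–Hillman-type adduct); the 2-alkene geometry is of no consequence later.

Step 11
Reactants: 14 methyl (2Z,5E)-7-chloro-2-(hydroxymethyl)-6-methylhepta-2,5-dienoate
Product: 15 methyl (2E,5E)-2-(bromomethyl)-7-chloro-6-methylhepta-2,5-dienoate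
Conditions: PBr3, Et2O, −10 °C
Reagents that add atoms: phosphorus tribromide, BrP(Br)Br
Why: Standard conversion of a Baylis–Hillman-type primary allylic alcohol into the 2-(bromomethyl)alk-2-enoate; either alkene isomer gives the same fluxional allylindium in step 12 and the allylic chloride is untouched.

Step 12
Reactants: 8 (3S,7S)-7-hydroxy-3,7-dimethylnon-8-ynal; 15 methyl (2E,5E)-2-(bromomethyl)-7-chloro-6-methylhepta-2,5-dienoate
Product: 18 (4S,5R)-4-[(2E)-4-chloro-3-methylbut-2-en-1-yl]-5-[(1R,2S,6S)-6-hydroxy-2,6-dimethyl-1-[(phenylamino)oxy]oct-7-yn-1-yl]-3-methylideneoxolan-2-one, via aminooxy aldehyde 16 (not isolated), via hydroxy ester 17 (not isolated)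
Conditions: L-proline (20 mol%), PhNO (1.05 equiv, slow addition), DMSO, 20 °C; then 15 (1.5 equiv), In powder (1.5 equiv), THF–H2O (1:1), 0 → 25 °C; then PPTS (cat.), CH2Cl2, 25 °C
Reagents that add atoms: nitrosobenzene, O=Nc1ccccc1
Why: Proposed new method: the L-proline enamine of 8 attacks the oxygen of nitrosobenzene through the carboxylic-acid-directed transition state of aldehyde α-aminoxylation and forms the C13–O bond with R configuration; the α-(N-phenylaminooxy) aldehyde is intercepted in the same flask by the allylindium from 15, with the aminooxy group (O,N donor) and the carbonyl oxygen chelating trivalent indium so that the γ-substituted 2-(methoxycarbonyl)allyl unit adds through a closed six-membered chair transition state on the face away from C12, giving the 13,14-syn and 14,1-syn arrangement (C14 R, C1 S), and the γ-hydroxy ester closes to the cis-lactone; the closest known reaction types are the one-pot proline aminoxylation–indium allylation of aldehydes with allyl bromide itself and the indium-mediated coupling of 2-(bromomethyl)alk-2-enoates with α-oxygenated aldehydes in water, which have not been merged nor run with a γ-substituted Baylis–Hillman bromide.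

Step 13
Reactants: 18 (4S,5R)-4-[(2E)-4-chloro-3-methylbut-2-en-1-yl]-5-[(1R,2S,6S)-6-hydroxy-2,6-dimethyl-1-[(phenylamino)oxy]oct-7-yn-1-yl]-3-methylideneoxolan-2-one
Product: 20 (1S,3E,8S,12S,13R,14R)-8,13-dihydroxycembra-3,15(17)-dien-6-yn-16,14-olide, via anilinooxy macrocyclic enyne 19 (not isolated)
Conditions: CuI (20 mol%), NaI, K2CO3, DMF (2 mM, slow addition of 18), 25 °C; then AcOH, Zn dust, 0 → 25 °C
Reagents that add atoms: none
Why: The copper acetylide allylation of step 8, run intramolecularly at high dilution, closes the 14-membered ring at C5–C6 while the anilinooxy group keeps the C13 oxygen masked against oxa-Michael addition, and Zn/AcOH then cleaves the N–O bond reductively without touching a stereocentre.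

Step 14
Reactants: 20 (1S,3E,8S,12S,13R,14R)-8,13-dihydroxycembra-3,15(17)-dien-6-yn-16,14-olide
Product: 21 (1S,3E,6Z,8S,12S,13R,14R)-8,13-dihydroxycembra-3,6,15(17)-trien-16,14-olide
Conditions: H2 (1 atm), Pd/CaCO3 poisoned with Pb(OAc)2 (Lindlar catalyst), quinoline, EtOAc, 25 °C
Reagents that add atoms: none
Why: Lindlar semi-hydrogenation adds H2 syn to the alkyne and gives the 6Z-alkene; the trisubstituted alkene and the electron-poor exocyclic methylene are not reduced on the poisoned catalyst.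

Step 15
Reactants: 21 (1S,3E,6Z,8S,12S,13R,14R)-8,13-dihydroxycembra-3,6,15(17)-trien-16,14-olide
Product: 22 (1S,3R,4R,6Z,8S,12S,13R,14R)-3,4-epoxy-8,13-dihydroxycembra-6,15(17)-dien-16,14-olide
Conditions: D-fructose-derived Shi ketone (30 mol%), KHSO5 (as 2KHSO5·KHSO4·K2SO4), K2CO3, Bu4NHSO4, MeCN–CH2(OMe)2–aq. Na2B4O7 buffer (pH 10.5), 0 °C
Reagents that add atoms: potassium peroxymonosulfate, [K+].[O-]S(=O)(=O)OO
Why: Shi asymmetric epoxidation: the chiral dioxirane transfers oxygen to the electron-rich trisubstituted (E)-alkene through a spiro transition state and gives the (3R,4R)-epoxide under reagent control, while the cis-disubstituted alkene and the α-methylene lactone are poor dioxirane substrates.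

**Compound list**

1 | (S)-citronellal, (3S)-3,7-dimethyloct-6-enal | O=CC[C@@H](C)CCC=C(C)C | starting material
2 | (6S)-8,8-dimethoxy-2,6-dimethyloct-2-ene | COC(OC)C[C@@H](C)CCC=C(C)C | intermediate
3 | (2E,6S)-8,8-dimethoxy-2,6-dimethyloct-2-en-1-ol | COC(OC)C[C@@H](C)CC/C=C(\C)CO | intermediate
4 | [(2R,3R)-3-[(3S)-5,5-dimethoxy-3-methylpentyl]-2-methyloxiran-2-yl]methanol | OC[C@@]1(C)O[C@@H]1CC[C@H](C)CC(OC)OC | intermediate
5 | (2S,6S)-8,8-dimethoxy-2,6-dimethyloctane-1,2-diol | OC[C@@](C)(O)CCC[C@H](C)CC(OC)OC | intermediate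
6 | (2S,6S)-2-hydroxy-8,8-dimethoxy-2,6-dimethyloctanal | O=C[C@@](C)(O)CCC[C@H](C)CC(OC)OC | intermediate (not isolated)
7 | (3S,7S)-9,9-dimethoxy-3,7-dimethylnon-1-yn-3-ol | C#C[C@@](C)(O)CCC[C@H](C)CC(OC)OC | intermediate
8 | (3S,7S)-7-hydroxy-3,7-dimethylnon-8-ynal | C#C[C@@](C)(O)CCC[C@H](C)CC=O | intermediate
9 | prenyl chloride, 1-chloro-3-methylbut-2-ene | CC(C)=CCCl | starting material
10 | (2E)-4-chloro-2-methylbut-2-en-1-ol | OC/C(C)=C/CCl | intermediate
11 | methyl propiolate | C#CC(=O)OC | starting material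
12 | methyl (5E)-7-hydroxy-6-methylhept-5-en-2-ynoate | COC(=O)C#CC/C=C(\C)CO | intermediate
13 | methyl (5E)-7-chloro-6-methylhept-5-en-2-ynoate | COC(=O)C#CC/C=C(\C)CCl | intermediate
14 | methyl (2Z,5E)-7-chloro-2-(hydroxymethyl)-6-methylhepta-2,5-dienoate | COC(=O)/C(CO)=C\C/C=C(\C)CCl | intermediate
15 | methyl (2E,5E)-2-(bromomethyl)-7-chloro-6-methylhepta-2,5-dienoate | COC(=O)/C(CBr)=C\C/C=C(\C)CCl | intermediate
16 | (2R,3S,7S)-7-hydroxy-3,7-dimethyl-2-[(phenylamino)oxy]non-8-ynal | C#C[C@@](C)(O)CCC[C@H](C)[C@@H](ONc1ccccc1)C=O | intermediate (not isolated)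
17 | methyl (3S,4R,5R,6S,10S)-3-[(2E)-4-chloro-3-methylbut-2-en-1-yl]-4,10-dihydroxy-6,10-dimethyl-2-methylidene-5-[(phenylamino)oxy]dodec-11-ynoate | COC(=O)C(=C)[C@H](C/C=C(\C)CCl)[C@@H](O)[C@H](ONc1ccccc1)[C@@H](C)CCC[C@](C)(O)C#C | intermediate (not isolated)
18 | (4S,5R)-4-[(2E)-4-chloro-3-methylbut-2-en-1-yl]-5-[(1R,2S,6S)-6-hydroxy-2,6-dimethyl-1-[(phenylamino)oxy]oct-7-yn-1-yl]-3-methylideneoxolan-2-one (cis-4,5-disubstituted α-methylene-γ-butyrolactone) | C=C1C(=O)O[C@@H]([C@H](ONc2ccccc2)[C@@H](C)CCC[C@](C)(O)C#C)[C@H]1C/C=C(\C)CCl | intermediate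
19 | (1S,3E,8S,12S,13R,14R)-8-hydroxy-13-[(phenylamino)oxy]cembra-3,15(17)-dien-6-yn-16,14-olide (14-membered enyne cis-fused to the α-methylene lactone) | C=C1C(=O)O[C@H]2[C@H](ONc3ccccc3)[C@@H](C)CCC[C@](C)(O)C#CC/C(C)=C/C[C@@H]12 | intermediate (not isolated)
20 | (1S,3E,8S,12S,13R,14R)-8,13-dihydroxycembra-3,15(17)-dien-6-yn-16,14-olide | C=C1C(=O)O[C@H]2[C@H](O)[C@@H](C)CCC[C@](C)(O)C#CC/C(C)=C/C[C@@H]12 | intermediate
21 | (1S,3E,6Z,8S,12S,13R,14R)-8,13-dihydroxycembra-3,6,15(17)-trien-16,14-olide | C=C1C(=O)O[C@H]2[C@H](O)[C@@H](C)CCC[C@](C)(O)/C=C\C/C(C)=C/C[C@@H]12 | intermediate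
22 | (1S,3R,4R,6Z,8S,12S,13R,14R)-3,4-epoxy-8,13-dihydroxycembra-6,15(17)-dien-16,14-olide (CNP0304380.1) | C=C1C(=O)O[C@H]2[C@H](O)[C@@H](C)CCC[C@](C)(O)/C=C\C[C@@]3(C)O[C@@H]3C[C@@H]12 | target

**Step count and risks**

Total step count: 15 (steps 1–6 east fragment, steps 7–11 west fragment, steps 12–15 union and endgame).
Longest linear sequence: 10 steps (1–6, then 12–15).

The three steps most likely to fail:

Step 12 (the proposed new cascade). The risks are weak chelation by the anilinooxy group (lower 13,14-syn selectivity), erosion of the α-stereocentre before allylation, and loss of bromide to N-allylation of proline. The fallback uses known reactions only; it sets out from 8 (with 15) and comes back to the route at 20. Aldehyde 8 is α-aminoxylated (L-proline, PhNO) and reduced in the same flask with NaBH4 to (2R,3S,7S)-3,7-dimethyl-2-[(phenylamino)oxy]non-8-yne-1,7-diol F1. Zn/AcOH cleaves the N–O bond to (2R,3S,7S)-3,7-dimethylnon-8-yne-1,2,7-triol F2. TEMPO/NaOCl/KBr (CH2Cl2–aq. NaHCO3, 0 °C) oxidises only the primary hydroxyl to (2R,3S,7S)-2,7-dihydroxy-3,7-dimethylnon-8-ynal F3, which is used crude. In powder and 15 in THF–H2O then give, through the precedented chelation of the free α-hydroxyl, methyl (3S,4R,5R,6S,10S)-3-[(2E)-4-chloro-3-methylbut-2-en-1-yl]-4,5,10-trihydroxy-6,10-dimethyl-2-methylidenedodec-11-ynoate F4. PPTS lactonises this to (4S,5R)-4-[(2E)-4-chloro-3-methylbut-2-en-1-yl]-5-[(1R,2S,6S)-1,6-dihydroxy-2,6-dimethyloct-7-yn-1-yl]-3-methylideneoxolan-2-one F5. Ring closure of F5 under the copper conditions of step 13 (no zinc stage needed) gives 20.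

Step 13 (macrocyclisation). The risks are oligomerisation, SN2′ attack at C3, and N-allylation of the anilinooxy group. The fallback replaces the alkylative ring closure by ring-closing alkyne metathesis; it sets out from 7 (with 15) and comes back to the route at 19, which Zn/AcOH converts into 20 as in step 13. Alkyne 7 is methylated at its terminus (n-BuLi 2.2 equiv, THF, −78 °C; MeI) to (4S,8S)-10,10-dimethoxy-4,8-dimethyldec-2-yn-4-ol F6 and hydrolysed to (3S,7S)-7-hydroxy-3,7-dimethyldec-8-ynal F7. The cascade of step 12 with 15 passes through (2R,3S,7S)-7-hydroxy-3,7-dimethyl-2-[(phenylamino)oxy]dec-8-ynal F8 and methyl (3S,4R,5R,6S,10S)-3-[(2E)-4-chloro-3-methylbut-2-en-1-yl]-4,10-dihydroxy-6,10-dimethyl-2-methylidene-5-[(phenylamino)oxy]tridec-11-ynoate F9 (neither isolated) to (4S,5R)-4-[(2E)-4-chloro-3-methylbut-2-en-1-yl]-5-[(1R,2S,6S)-6-hydroxy-2,6-dimethyl-1-[(phenylamino)oxy]non-7-yn-1-yl]-3-methylideneoxolan-2-one F10. The allylic chloride is coupled with propyne (CuI, NaI, K2CO3, DMF) to (4S,5R)-5-[(1R,2S,6S)-6-hydroxy-2,6-dimethyl-1-[(phenylamino)oxy]non-7-yn-1-yl]-4-[(2E)-3-methylhept-2-en-5-yn-1-yl]-3-methylideneoxolan-2-one F11. Ring-closing alkyne metathesis (Mo(≡CC6H4OMe-4)(OSiPh3)3, 5 Å MS, toluene, 80 °C, 2 mM; the tertiary hydroxyl transiently silylated if it slows the catalyst) expels but-2-yne and gives 19.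

Step 15 (final epoxidation on the macrocycle). The risks are competing oxidation of the 6Z-allylic alkene and base sensitivity of the lactone. The fallback changes the order so that the epoxide is installed while no second electron-rich alkene is present; it sets out from 20 and comes back to the route at 22. Enyne 20 is epoxidised with the Shi ketone/KHSO5 system to (1S,3R,4R,8S,12S,13R,14R)-3,4-epoxy-8,13-dihydroxycembr-15(17)-en-6-yn-16,14-olide F12, and the Lindlar reduction of step 14 is then run last to give 22.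

Further compounds
F1 | step 12 | (2R,3S,7S)-3,7-dimethyl-2-[(phenylamino)oxy]non-8-yne-1,7-diol | C#C[C@@](C)(O)CCC[C@H](C)[C@@H](ONc1ccccc1)CO
F2 | step 12 | (2R,3S,7S)-3,7-dimethylnon-8-yne-1,2,7-triol | C#C[C@@](C)(O)CCC[C@H](C)[C@@H](O)CO
F3 | step 12 | (2R,3S,7S)-2,7-dihydroxy-3,7-dimethylnon-8-ynal | C#C[C@@](C)(O)CCC[C@H](C)[C@@H](O)C=O
F4 | step 12 | methyl (3S,4R,5R,6S,10S)-3-[(2E)-4-chloro-3-methylbut-2-en-1-yl]-4,5,10-trihydroxy-6,10-dimethyl-2-methylidenedodec-11-ynoate | COC(=O)C(=C)[C@H](C/C=C(\C)CCl)[C@@H](O)[C@H](O)[C@@H](C)CCC[C@](C)(O)C#C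
F5 | step 12 | (4S,5R)-4-[(2E)-4-chloro-3-methylbut-2-en-1-yl]-5-[(1R,2S,6S)-1,6-dihydroxy-2,6-dimethyloct-7-yn-1-yl]-3-methylideneoxolan-2-one | C=C1C(=O)O[C@@H]([C@H](O)[C@@H](C)CCC[C@](C)(O)C#C)[C@H]1C/C=C(\C)CCl
F6 | step 13 | (4S,8S)-10,10-dimethoxy-4,8-dimethyldec-2-yn-4-ol | CC#C[C@@](C)(O)CCC[C@H](C)CC(OC)OC
F7 | step 13 | (3S,7S)-7-hydroxy-3,7-dimethyldec-8-ynal | CC#C[C@@](C)(O)CCC[C@H](C)CC=O
F8 | step 13 | (2R,3S,7S)-7-hydroxy-3,7-dimethyl-2-[(phenylamino)oxy]dec-8-ynal | CC#C[C@@](C)(O)CCC[C@H](C)[C@@H](ONc1ccccc1)C=O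
F9 | step 13 | methyl (3S,4R,5R,6S,10S)-3-[(2E)-4-chloro-3-methylbut-2-en-1-yl]-4,10-dihydroxy-6,10-dimethyl-2-methylidene-5-[(phenylamino)oxy]tridec-11-ynoate | COC(=O)C(=C)[C@H](C/C=C(\C)CCl)[C@@H](O)[C@H](ONc1ccccc1)[C@@H](C)CCC[C@](C)(O)C#CC
F10 | step 13 | (4S,5R)-4-[(2E)-4-chloro-3-methylbut-2-en-1-yl]-5-[(1R,2S,6S)-6-hydroxy-2,6-dimethyl-1-[(phenylamino)oxy]non-7-yn-1-yl]-3-methylideneoxolan-2-one | C=C1C(=O)O[C@@H]([C@H](ONc2ccccc2)[C@@H](C)CCC[C@](C)(O)C#CC)[C@H]1C/C=C(\C)CCl
F11 | step 13 | (4S,5R)-5-[(1R,2S,6S)-6-hydroxy-2,6-dimethyl-1-[(phenylamino)oxy]non-7-yn-1-yl]-4-[(2E)-3-methylhept-2-en-5-yn-1-yl]-3-methylideneoxolan-2-one | C=C1C(=O)O[C@@H]([C@H](ONc2ccccc2)[C@@H](C)CCC[C@](C)(O)C#CC)[C@H]1C/C=C(\C)CC#CC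
F12 | step 15 | (1S,3R,4R,8S,12S,13R,14R)-3,4-epoxy-8,13-dihydroxycembr-15(17)-en-6-yn-16,14-olide | C=C1C(=O)O[C@H]2[C@H](O)[C@@H](C)CCC[C@](C)(O)C#CC[C@@]3(C)O[C@@H]3C[C@@H]12
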